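**Retrosynthetic overview**
1. Ether cleavage and C4 oxidation lead back to a protected (2S,4S)-flavan-4-ol; ring C is the only ring that has to be built.
2. Ring C is cut at the aryl ether bond O1–C8a. O1 joins the benzylic stereocentre C2 to C8a of ring A, so a C8a bromide and the free carbinol of a (1S,3S)-1,3-diaryl-1,3-propanediol can be joined by palladium-catalysed O-arylation while the C2–O bond is never broken.
3. The diol comes from a chalcone by Juliá–Colonna epoxidation (sets C2), reductive opening at the α-carbon and 1,3-anti reduction. The chalcone comes from 2'-bromo-4',6'-dimethoxyacetophenone and a biaryl aldehyde by Claisen–Schmidt condensation.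
4. The biaryl bond C3'–C8'' is made by Suzuki coupling of 8-iodo-tri-O-benzylapigenin with the 3-pinacolboronate of 4-benzyloxybenzaldehyde.
5. Ring order: rings A and B and the whole flavone are carried in from the starting arenes and apigenin; ring C is closed last among the rings (step 11).

Key step: step 11

Remark: C1 of diol 13 (C4 of 14) is set S by the anti reduction but is oxidised in step 12, so only C3 of the diol (future C2) has to be enantiopure; poly-D-leucine is taken as prepared from D-leucine N-carboxyanhydride.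
In the names, "tri-O-benzylapigenin-8-yl" stands for 5,7-bis(benzyloxy)-2-[4-(benzyloxy)phenyl]-4-oxo-4H-chromen-8-yl.

Step 1
Reactants: 1 1-bromo-3,5-dimethoxybenzene
Product: 2 1-(2-bromo-4,6-dimethoxyphenyl)ethan-1-one
Conditions: AcCl, AlCl3, CH2Cl2, 0 °C
Reagents that add atoms: acetyl chloride, CC(Cl)=O
Why: Friedel–Crafts acylation should go to C2, para to one methoxy group and ortho to the other, the same position this arene takes in Vilsmeier formylation.

Step 2
Reactants: 3 apigenin
Product: 4 5,7,4'-tri-O-benzylapigenin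
Conditions: BnBr (excess), K2CO3, DMF, 80 °C
Reagents that add atoms: benzyl bromide, BrCc1ccccc1
Why: Williamson ether synthesis; heating in DMF with excess bromide is needed so that the hydrogen-bonded 5-hydroxyl is alkylated as well as the 7- and 4'-hydroxyls.

Step 3
Reactants: 4 5,7,4'-tri-O-benzylapigenin
Product: 5 8-iodo-5,7,4'-tri-O-benzylapigenin
Conditions: I2, CF3CO2Ag, CH2Cl2, 0 °C to rt
Reagents that add atoms: iodine, II
Why: Electrophilic aromatic iodination of the phloroglucinol-type ring A; with the 5-oxygen alkylated, 5,7-dialkoxyflavones are iodinated at C8 and not at C6.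

Step 4
Reactants: 6 3-bromo-4-hydroxybenzaldehyde
Product: 7 4-(benzyloxy)-3-bromobenzaldehyde
Conditions: BnBr, K2CO3, DMF, rt
Reagents that add atoms: benzyl bromide, BrCc1ccccc1
Why: Williamson ether synthesis on an acidic para-formyl phenol, which should proceed cleanly at room temperature.

Step 5
Reactants: 7 4-(benzyloxy)-3-bromobenzaldehyde
Product: 8 4-(benzyloxy)-3-(4,4,5,5-tetramethyl-1,3,2-dioxaborolan-2-yl)benzaldehyde
Conditions: B2pin2, PdCl2(dppf) (cat.), KOAc, 1,4-dioxane, 90 °C
Reagents that add atoms: bis(pinacolato)diboron, CC1(C)OB(OC1(C)C)B1OC(C)(C)C(C)(C)O1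
Why: Miyaura borylation of an aryl bromide; the weak base KOAc leaves the aldehyde untouched and does not promote homocoupling.

Step 6
Reactants: 5 8-iodo-5,7,4'-tri-O-benzylapigenin; 8 4-(benzyloxy)-3-(4,4,5,5-tetramethyl-1,3,2-dioxaborolan-2-yl)benzaldehyde
Product: 9 4-(benzyloxy)-3-(tri-O-benzylapigenin-8-yl)benzaldehyde
Conditions: Pd(OAc)2 (cat.), SPhos, K3PO4, toluene/H2O, 90 °C
Reagents that add atoms: none
Why: Suzuki–Miyaura coupling; the dialkylbiarylphosphine SPhos is chosen because the biaryl carries three ortho substituents, and the iodide is the only halide present.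

Step 7
Reactants: 2 1-(2-bromo-4,6-dimethoxyphenyl)ethan-1-one; 9 4-(benzyloxy)-3-(tri-O-benzylapigenin-8-yl)benzaldehyde
Product: 10 (E)-1-(2-bromo-4,6-dimethoxyphenyl)-3-[4-(benzyloxy)-3-(tri-O-benzylapigenin-8-yl)phenyl]prop-2-en-1-one
Conditions: KOH, EtOH/THF, rt
Reagents that add atoms: none
Why: Claisen–Schmidt condensation of a methyl ketone with a non-enolisable aldehyde, with E1cB dehydration to the E-enone; room temperature is kept so that hydroxide does not open the flavone pyranone.

Step 8
Reactants: 10 (E)-chalcone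
Product: 11 (2-bromo-4,6-dimethoxyphenyl){(2S,3R)-3-[4-(benzyloxy)-3-(tri-O-benzylapigenin-8-yl)phenyl]oxiran-2-yl}methanone
Conditions: poly-D-leucine (immobilised), urea–H2O2, DBU, THF, rt
Reagents that add atoms: urea–hydrogen peroxide, NC(N)=O.OO
Why: Juliá–Colonna epoxidation (Weitz–Scheffer addition of hydroperoxide to the enone held at the N-terminus of the polypeptide helix); poly-L-leucine gives (2R,3S)-epoxychalcones, so poly-D-leucine should give the (2S,3R)-epoxide, whose C3–O bond becomes the C2–O1 bond of the target.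

Step 9
Reactants: 11 (2S,3R)-epoxy ketone
Product: 12 (3S)-1-(2-bromo-4,6-dimethoxyphenyl)-3-hydroxy-3-[4-(benzyloxy)-3-(tri-O-benzylapigenin-8-yl)phenyl]propan-1-one
Conditions: SmI2 (2.2 equiv), THF/MeOH, −90 °C, then pH 7 buffer
Reagents that add atoms: none
Why: Reductive opening of an α,β-epoxy ketone by single-electron transfer: the ketyl expels the α-oxygen and the samarium enolate is protonated, so the β C–O bond and its configuration are untouched (the descriptor changes from 3R to 3S only because the priorities change), and the cold, HMPA-free conditions should spare the aryl bromide and the flavone.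

Step 10
Reactants: 12 (3S)-β-hydroxy ketone
Product: 13 (1S,3S)-1-(2-bromo-4,6-dimethoxyphenyl)-3-[4-(benzyloxy)-3-(tri-O-benzylapigenin-8-yl)phenyl]propane-1,3-diol
Conditions: Me4NBH(OAc)3, MeCN/AcOH, −30 °C, then cold aq. NaHCO3/Rochelle salt
Reagents that add atoms: none
Why: Evans–Saksena reduction: the C3 hydroxyl exchanges onto boron and hydride is delivered intramolecularly through a chair transition state, which should set C1 as S (1,3-anti); the flavone carbonyl has no directing hydroxyl and is not reduced.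

Step 11
Reactants: 13 (1S,3S)-diol
Product: 14 (2S,4S)-5,7-dimethoxy-2-[4-(benzyloxy)-3-(tri-O-benzylapigenin-8-yl)phenyl]chroman-4-ol (2,4-cis)
Conditions: Pd(OAc)2 (5 mol %), 2-(di-tert-butylphosphino)-1,1'-binaphthyl (6 mol %), Cs2CO3, toluene, 70 °C
Reagents that add atoms: none
Why: Zerovalent palladium, formed from Pd(OAc)2 and the phosphine, inserts into the C8a–Br bond; carbonate deprotonates the palladium-bound C3 hydroxyl to give a seven-membered aryl(alkoxo)palladacycle of divalent palladium, and C–O reductive elimination forms O1–C8a. The closest known reaction is the palladium-catalysed intramolecular etherification of aryl bromides with enantiopure secondary alcohols, which gives 2-substituted chromans without loss of configuration. Ring C closes as a six-membered ring by O-arylation, that is by reductive elimination from the seven-membered palladacycle (a 6-exo-type attack of the C3 oxygen on C8a). No stereocentre is formed: the C3–O bond (future C2–O1) and the C1 carbinol are never broken, so 14 should be (2S,4S) by retention. The step needs the C3 hydroxyl to react and not the C1 hydroxyl, and C–O reductive elimination to outrun β-hydride elimination: the C1 alkoxide can only chelate palladium in a five-membered ring that would have to eliminate to a four-membered benzoxete and whose C1–H lies far from the syn-coplanar geometry needed for hydride transfer, so it exchanges back, while the bulky di-tert-butylphosphine presses aryl and alkoxide together. The diol is used because the β-hydroxy ketone 12 would dehydrate to the chalcone under carbonate.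

Step 12
Reactants: 14 (2S,4S)-flavan-4-ol
Product: 15 (2S)-5,7-dimethoxy-2-[4-(benzyloxy)-3-(tri-O-benzylapigenin-8-yl)phenyl]chroman-4-one
Conditions: Dess–Martin periodinane, pyridine, CH2Cl2, 0 °C to rt
Reagents that add atoms: none
Why: Dess–Martin oxidation of the only free hydroxyl; the pyridine buffer protects the acid-labile, electron-rich benzylic alcohol from ionisation and the conditions should not epimerise C2.

Step 13
Reactants: 15 (2S)-protected flavanone
Product: 16 CNP0107492.1, (2S)-5-hydroxy-2-{4-hydroxy-3-[5,7-dihydroxy-2-(4-hydroxyphenyl)-4-oxo-4H-chromen-8-yl]phenyl}-7-methoxy-2,3-dihydro-4H-chromen-4-one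
Conditions: BCl3 (excess), pentamethylbenzene, CH2Cl2, −78 °C to rt, then MeOH/H2O
Reagents that add atoms: none
Why: Lewis-acid ether cleavage: BCl3 removes the four benzyl groups (pentamethylbenzene traps the benzyl cations) and, through the six-membered chelate with the C4 carbonyl, only the 5-O-methyl group, while the unchelated 7-O-methyl ether should survive.

**Compound list**
1 | 1-bromo-3,5-dimethoxybenzene | COc1cc(Br)cc(OC)c1 | starting material
2 | 1-(2-bromo-4,6-dimethoxyphenyl)ethan-1-one | COc1cc(Br)c(C(C)=O)c(OC)c1 | intermediate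
3 | apigenin | O=c1cc(-c2ccc(O)cc2)oc2cc(O)cc(O)c12 | starting material
4 | 5,7,4'-tri-O-benzylapigenin | O=c1cc(-c2ccc(OCc3ccccc3)cc2)oc2cc(OCc3ccccc3)cc(OCc3ccccc3)c12 | intermediate
5 | 8-iodo-5,7,4'-tri-O-benzylapigenin | Ic1c(OCc2ccccc2)cc(OCc2ccccc2)c2c(=O)cc(-c3ccc(OCc4ccccc4)cc3)oc12 | intermediate
6 | 3-bromo-4-hydroxybenzaldehyde | O=Cc1ccc(O)c(Br)c1 | starting material
7 | 4-(benzyloxy)-3-bromobenzaldehyde | O=Cc1ccc(OCc2ccccc2)c(Br)c1 | intermediate
8 | 4-(benzyloxy)-3-(4,4,5,5-tetramethyl-1,3,2-dioxaborolan-2-yl)benzaldehyde | O=Cc1ccc(OCc2ccccc2)c(B2OC(C)(C)C(C)(C)O2)c1 | intermediate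
9 | 4-(benzyloxy)-3-(tri-O-benzylapigenin-8-yl)benzaldehyde | O=Cc1ccc(OCc2ccccc2)c(-c2c(OCc3ccccc3)cc(OCc3ccccc3)c3c(=O)cc(-c4ccc(OCc5ccccc5)cc4)oc23)c1 | intermediate
10 | (E)-1-(2-bromo-4,6-dimethoxyphenyl)-3-[4-(benzyloxy)-3-(tri-O-benzylapigenin-8-yl)phenyl]prop-2-en-1-one | COc1cc(Br)c(C(=O)/C=C/c2ccc(OCc3ccccc3)c(-c3c(OCc4ccccc4)cc(OCc4ccccc4)c4c(=O)cc(-c5ccc(OCc6ccccc6)cc5)oc34)c2)c(OC)c1 | intermediate
11 | (2-bromo-4,6-dimethoxyphenyl){(2S,3R)-3-[4-(benzyloxy)-3-(tri-O-benzylapigenin-8-yl)phenyl]oxiran-2-yl}methanone | COc1cc(Br)c(C(=O)[C@H]7O[C@@H]7c2ccc(OCc3ccccc3)c(-c3c(OCc4ccccc4)cc(OCc4ccccc4)c4c(=O)cc(-c5ccc(OCc6ccccc6)cc5)oc34)c2)c(OC)c1 | intermediate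
12 | (3S)-1-(2-bromo-4,6-dimethoxyphenyl)-3-hydroxy-3-[4-(benzyloxy)-3-(tri-O-benzylapigenin-8-yl)phenyl]propan-1-one | COc1cc(Br)c(C(=O)C[C@H](O)c2ccc(OCc3ccccc3)c(-c3c(OCc4ccccc4)cc(OCc4ccccc4)c4c(=O)cc(-c5ccc(OCc6ccccc6)cc5)oc34)c2)c(OC)c1 | intermediate
13 | (1S,3S)-1-(2-bromo-4,6-dimethoxyphenyl)-3-[4-(benzyloxy)-3-(tri-O-benzylapigenin-8-yl)phenyl]propane-1,3-diol | COc1cc(Br)c([C@@H](O)C[C@H](O)c2ccc(OCc3ccccc3)c(-c3c(OCc4ccccc4)cc(OCc4ccccc4)c4c(=O)cc(-c5ccc(OCc6ccccc6)cc5)oc34)c2)c(OC)c1 | intermediate
14 | (2S,4S)-5,7-dimethoxy-2-[4-(benzyloxy)-3-(tri-O-benzylapigenin-8-yl)phenyl]chroman-4-ol | COc1cc(OC)c2c(c1)O[C@H](c1ccc(OCc3ccccc3)c(-c3c(OCc4ccccc4)cc(OCc4ccccc4)c4c(=O)cc(-c5ccc(OCc6ccccc6)cc5)oc34)c1)C[C@@H]2O | intermediate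
15 | (2S)-5,7-dimethoxy-2-[4-(benzyloxy)-3-(tri-O-benzylapigenin-8-yl)phenyl]chroman-4-one | COc1cc(OC)c2c(c1)O[C@H](c1ccc(OCc3ccccc3)c(-c3c(OCc4ccccc4)cc(OCc4ccccc4)c4c(=O)cc(-c5ccc(OCc6ccccc6)cc5)oc34)c1)CC2=O | intermediate
16 | CNP0107492.1, (2S)-5-hydroxy-2-{4-hydroxy-3-[5,7-dihydroxy-2-(4-hydroxyphenyl)-4-oxo-4H-chromen-8-yl]phenyl}-7-methoxy-2,3-dihydro-4H-chromen-4-one | COc1cc(O)c2c(c1)O[C@H](c1ccc(O)c(-c3c(O)cc(O)c4c(=O)cc(-c5ccc(O)cc5)oc34)c1)CC2=O | target

**Step count**
Total: 13 steps. Longest linear sequence: 10 steps (steps 2, 3 and 6–13 from apigenin 3; equally steps 4–13 from 6).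

**Steps most likely to fail**

Step 11 (key step). The arylpalladium bromide may be diverted: the C1 alkoxide can hold the metal in a chelate and, after ring opening of that chelate, transfer hydride, so that the benzylic alcohol is oxidised and the bromide is lost. β-Hydride elimination from the C3 alkoxide may also outrun C–O reductive elimination. The fallback closes ring C at the other ether bond, O1–C2, and sets out from aldehyde 9. Claisen–Schmidt condensation of 9 with commercial 2'-hydroxy-4',6'-dimethoxyacetophenone (KOH, EtOH/THF, rt) should give the (E)-2'-hydroxychalcone F1. Heating F1 with NaOAc in EtOH should close the ring by intramolecular oxa-Michael addition to the racemic 5,7-dimethoxyflavanone F2. Separation of the enantiomers of F2 on a chiral stationary phase then gives the (S)-enantiomer, which is flavanone 15, where the route is rejoined.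

Step 8. The di-ortho-substituted aryl ketone is twisted and may bind poorly to the polypeptide, so hydroperoxide addition may be slow and the facial selectivity poor. The fallback sets out from chalcone 10 and forms the C3–O bond through boron. Copper-catalysed conjugate borylation (CuCl, NaOtBu, a Josiphos-type ferrocenyl diphosphine in the enantiomeric form that gives the S product, B2pin2, MeOH, THF, rt) should give the (S)-β-pinacolboryl ketone F3. Oxidation of F3 with NaBO3·4H2O in THF/H2O replaces boron by hydroxyl with retention and returns to the route at β-hydroxy ketone 12, so steps 8 and 9 are bypassed.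

Step 13. The risks are over-cleavage with loss of the 7-O-methyl group, C-benzylation of the electron-rich rings by benzyl cations that escape the scavenger, and Lewis-acid opening of ring C with erosion of C2. The fallback separates the two kinds of ether cleavage and sets out from flavanone 15. Hydrogenolysis (H2, Pd/C, THF/MeOH, rt) should remove the four benzyl groups under neutral conditions and give the (2S)-5,7-di-O-methyl tetraphenol F4. Chelation-assisted demethylation of F4 with AlCl3 in MeCN then cleaves only the 5-O-methyl group and arrives at target 16.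

**Further compounds**
F1 | step 11 | (E)-1-(2-hydroxy-4,6-dimethoxyphenyl)-3-[4-(benzyloxy)-3-(tri-O-benzylapigenin-8-yl)phenyl]prop-2-en-1-one | COc1cc(O)c(C(=O)/C=C/c2ccc(OCc3ccccc3)c(-c3c(OCc4ccccc4)cc(OCc4ccccc4)c4c(=O)cc(-c5ccc(OCc6ccccc6)cc5)oc34)c2)c(OC)c1
F2 | step 11 | racemic 5,7-dimethoxy-2-[4-(benzyloxy)-3-(tri-O-benzylapigenin-8-yl)phenyl]chroman-4-one | COc1cc(OC)c2c(c1)OC(c1ccc(OCc3ccccc3)c(-c3c(OCc4ccccc4)cc(OCc4ccccc4)c4c(=O)cc(-c5ccc(OCc6ccccc6)cc5)oc34)c1)CC2=O
F3 | step 8 | (3S)-1-(2-bromo-4,6-dimethoxyphenyl)-3-(4,4,5,5-tetramethyl-1,3,2-dioxaborolan-2-yl)-3-[4-(benzyloxy)-3-(tri-O-benzylapigenin-8-yl)phenyl]propan-1-one | COc1cc(Br)c(C(=O)C[C@H](B7OC(C)(C)C(C)(C)O7)c2ccc(OCc3ccccc3)c(-c3c(OCc4ccccc4)cc(OCc4ccccc4)c4c(=O)cc(-c5ccc(OCc6ccccc6)cc5)oc34)c2)c(OC)c1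
F4 | step 13 | (2S)-2-{4-hydroxy-3-[5,7-dihydroxy-2-(4-hydroxyphenyl)-4-oxo-4H-chromen-8-yl]phenyl}-5,7-dimethoxychroman-4-one | COc1cc(OC)c2c(c1)O[C@H](c1ccc(O)c(-c3c(O)cc(O)c4c(=O)cc(-c5ccc(O)cc5)oc34)c1)CC2=O
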